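**Plan**

1. Numbering (ent-kaurane type): ring A = C1(OAc)-C2-C3-C4(Me2)-C5-C10. The cyclopentane is C5, C6(OH), C8, C9, C10. The lactone bridge is C8-C7(=O)-O-C20-C10. Ring C is C8, C9, C11(OH), C12, C13, C14. The acrylate is C16(=C17H2)-C15O2Me on C13.
2. Cuts: (i) C12-C13 (ring C); (ii) C13=C16 of the transposed acceptor (cross metathesis on a C8 allyl group); (iii) C9-C10, C6-C8 and O20-C7 in one reductive annulation. This leaves a ring-A epoxy aldehyde (C1-C6, C10, C20) and a five-carbon enelactone (C7, C8, C9, C11, C12).
3. Enabling feature: C13-C16(=C17) is an ester-bearing allyl system, so its transposed form C13=C16(CO2Me)-C17H2-SO2Ph is a polarity-matched radical trap that gives the methylidene back on fragmentation. C12 is a bare CH2 beside carbinol C11, the CH2OH end of a 1,2-diol, and hence a primary radical. Both arms sit gauche on the adjacent atoms C8/C9 of the rigid 3-oxabicyclo[3.2.1]octan-2-one.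
4. Forward: ring A (steps 1-6) and the enelactone (steps 7-11) merge in step 13. That step builds the cyclopentane and, by acyl shift out of the temporary C7-O12 ring, the bridged lactone. Ring C closes last (step 16), and desilylation ends the route.
5. Stereochemistry: C5 comes from a catalytic asymmetric conjugate addition, C1 from C5 (Luche reduction), and C11 from (R)-but-3-ene-1,2-diol. C9 forms anti to O11 and C10 anti to C6/O1. C8 and C6 follow from the ring constraints of the aldol, and C13 from the chair with axial C7.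

Key step: step 16

Remark: 22, 23, F3 and F4 are drawn as the Z olefins. The E isomers give the same C16 radical, so the geometry need not be controlled.

**Step 1**
Reactants: 1 4,4-dimethylcyclohex-2-en-1-one; 2 hex-1-yne
Product: 4 (2R,3S)-3-[(E)-hex-1-enyl]-2-(hydroxymethyl)-4,4-dimethylcyclohexan-1-one (CH2OH trans to hexenyl), via hexenylzirconocene chloride 3 (not isolated)
Conditions: Cp2Zr(H)Cl, 2, THF, rt; [Rh(cod)(MeCN)2]BF4 (5 mol %), (R)-BINAP, 1, rt; monomeric HCHO in THF, -78 to 0 °C; aq NH4Cl
Reagents that add atoms: formaldehyde, C=O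
Why: Hydrozirconation and rhodium(I)/BINAP-catalysed asymmetric 1,4-addition set C5 under catalyst control, and the regiodefined zirconium enolate undergoes an aldol reaction with formaldehyde anti to the new group, so that C20 lands on C10 and not on C2.

**Step 2**
Reactants: 4 (2R,3S)-hydroxymethyl ketone
Product: 6 (3R)-3-[(E)-hex-1-enyl]-4,4-dimethyl-2-methylidenecyclohexan-1-one, via primary mesylate 5 (not isolated)
Conditions: MsCl, Et3N, CH2Cl2, 0 °C; DBU, rt
Reagents that add atoms: none
Why: Mesylation and E1cB elimination of a β-hydroxy ketone should give the exocyclic enone without touching C5.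

**Step 3**
Reactants: 6 methylidene ketone
Product: 7 (1S,3R)-3-[(E)-hex-1-enyl]-4,4-dimethyl-2-methylidenecyclohexan-1-ol (OH cis to hexenyl)
Conditions: NaBH4, CeCl3·7H2O, MeOH, -78 to 0 °C
Reagents that add atoms: none
Why: The Luche reduction is 1,2-selective, and hydride should arrive on the ring face opposite the hexenyl group in either chair, which sets C1 as the 1,3-cis alcohol.

**Step 4**
Reactants: 7 allylic alcohol
Product: 8 (3S,4S,8R)-8-[(E)-hex-1-enyl]-7,7-dimethyl-1-oxaspiro[2.5]octan-4-ol (oxirane O cis to OH)
Conditions: VO(acac)2 (cat.), t-BuOOH, CH2Cl2, 0 °C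
Reagents that add atoms: tert-butyl hydroperoxide, CC(C)(C)OO
Why: Hydroxyl-directed vanadium-catalysed epoxidation selects the allylic 1,1-disubstituted alkene over the remote hexenyl group, and the C10 configuration made here is erased again in step 13.

**Step 5**
Reactants: 8 epoxy alcohol
Product: 9 (3S,4S,8R)-8-[(E)-hex-1-enyl]-7,7-dimethyl-1-oxaspiro[2.5]octan-4-yl acetate
Conditions: Ac2O, DMAP (cat.), pyridine, 0 °C to rt
Reagents that add atoms: acetic anhydride, CC(=O)OC(C)=O
Why: Standard acetylation installs the C1 acetate of the target while C1-OH is the only hydroxyl present, which is possible because no later step uses a strong base or a hydride.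

**Step 6**
Reactants: 9 epoxy acetate
Product: 10 (3S,4S,8R)-8-formyl-7,7-dimethyl-1-oxaspiro[2.5]octan-4-yl acetate
Conditions: O3, CH2Cl2, -78 °C; Me2S; used at once
Reagents that add atoms: ozone, [O-][O+]=O
Why: Ozonolysis with reductive work-up cleaves the only alkene to unveil the C6 aldehyde, whose C5 centre already has the more stable equatorial arrangement.

**Step 7**
Reactants: 11 (2R)-but-3-ene-1,2-diol
Product: 12 (2R)-2-hydroxybut-3-en-1-yl prop-2-enoate
Conditions: acryloyl chloride (1 equiv), 2,4,6-collidine, CH2Cl2, -78 °C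
Reagents that add atoms: acryloyl chloride, C=CC(=O)Cl
Why: Low-temperature acylation with a hindered pyridine base is selective for the primary hydroxyl of a 1,2-diol.

**Step 8**
Reactants: 12 hydroxy acrylate
Product: 13 (2R)-2-(tert-butyldimethylsilyloxy)but-3-en-1-yl prop-2-enoate
Conditions: TBSOTf, 2,6-lutidine, CH2Cl2, -78 °C
Reagents that add atoms: tert-butyldimethylsilyl triflate, CC(C)(C)[Si](C)(C)OS(=O)(=O)C(F)(F)F
Why: Silylation with the triflate at low temperature protects O11 faster than the acrylate can migrate.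

**Step 9**
Reactants: 13 silyloxy diene ester
Product: 14 (5R)-5-(tert-butyldimethylsilyloxy)-5,6-dihydro-2H-pyran-2-one
Conditions: (H2IMes)(PCy3)Cl2Ru=CHPh (5 mol %), CH2Cl2, reflux
Reagents that add atoms: none
Why: Ring-closing metathesis of an acrylate with an allylic ether is a standard entry to 5,6-dihydropyran-2-ones and leaves C11 untouched.

**Step 10**
Reactants: 14 enelactone
Product: 16 (5R)-3-bromo-5-(tert-butyldimethylsilyloxy)-5,6-dihydro-2H-pyran-2-one, via trans-3,4-dibromide 15 (not isolated)
Conditions: Br2, CH2Cl2, 0 °C; Et3N, 0 °C to rt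
Reagents that add atoms: bromine, BrBr
Why: Bromine addition followed by dehydrobromination through the acidic α-hydrogen is the usual way to α-bromo enelactones.

**Step 11**
Reactants: 16 bromo enelactone
Product: 17 (5R)-3-allyl-5-(tert-butyldimethylsilyloxy)-5,6-dihydro-2H-pyran-2-one
Conditions: allylSnBu3, Pd2(dba)3 (2.5 mol %), AsPh3, NMP, 50 °C
Reagents that add atoms: allyltributylstannane, C=CC[Sn](CCCC)(CCCC)CCCC
Why: Stille coupling of an α-bromo enoate with an allylstannane places the C14-C13 arm on C8 under neutral conditions.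

**Step 12**
Reactants: 18 methyl 2-(bromomethyl)prop-2-enoate
Product: 19 methyl 2-[(phenylsulfonyl)methyl]prop-2-enoate
Conditions: PhSO2Na, MeOH, reflux
Reagents that add atoms: sodium benzenesulfinate, [Na+].[O-]S(=O)c1ccccc1
Why: S-alkylation of the sulfinate by the allylic bromide (SN2 and SN2′ are degenerate here) gives the allyl sulfone.

**Step 13**
Reactants: 10 ring-A epoxy aldehyde; 17 allyl enelactone (2 equiv)
Product: 21 bridged 7,20-lactone with 1-OAc, 6-OH, C8 allyl, 11-OTBS and free C12-OH (C1, C5, C6, C8, C9, C10, C11 as in 25), via fused C7-O12 lactone diol 20 (not isolated)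
Conditions: Cp2TiCl2 (3 equiv), Zn, THF, rt; added over 2 h to 10 + 17, THF, 0 to 40 °C; aq NaH2PO4
Reagents that add atoms: none
Why: Proposed new method: Cp2TiCl should open the epoxide homolytically to the tertiary C10 radical, which adds to C9 of 17 anti to the C11 silyloxy group and, on ring A, anti to the cis-disposed C5 formyl and C1 acetoxy groups; a second titanium(III) then reduces the C8 α-acyl radical to a titanium(IV) enolate that can reach the C6 aldehyde only on the face cis to C10 (five-membered closure), which fixes C8 and puts O6 on the less hindered exo side trans to C4; finally the C20 titanium alkoxide transacylates C7, driven by loss of the trans-diaxial C10/OTBS strain in 20 and by the gem-dialkyl effect, and frees C12-OH; the closest known types are the titanocene(III) epoxide/acrylate reductive coupling with in situ lactonisation and the samarium(II) radical conjugate addition/enolate aldol cascade.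

**Step 14**
Reactants: 21 allyl lactone diol; 19 sulfonylmethyl acrylate (5 equiv)
Product: 22 C8-CH2-CH=C(CO2Me)CH2SO2Ph derivative of 21 (Z drawn)
Conditions: (H2IMes)Cl2Ru=CH(2-iPrOC6H4) (10 mol %), PhMe, 80 °C
Reagents that add atoms: none
Why: Cross metathesis of a terminal alkene with an excess of a non-dimerising 2-substituted acrylate, as known for methacrylates, should give the trisubstituted enoate and tolerates the free hydroxyls.

**Step 15**
Reactants: 22 allyl sulfone alcohol
Product: 23 C12 iodide of 22
Conditions: I2, PPh3, imidazole, CH2Cl2, 0 °C to rt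
Reagents that add atoms: iodine, II
Why: Appel-type iodination converts only the primary C12-OH, because the C6 carbinol is secondary and flanked by C8 and C5, and it makes the acyl shift of step 13 irreversible.

**Step 16**
Reactants: 23 iodo allyl sulfone
Product: 24 11-O-TBS ether of the target
Conditions: (Bu3Sn)2 (1.1 equiv), hν (sunlamp), PhH (0.005 M), 60 °C
Reagents that add atoms: none
Why: Photolysis of the ditin gives Bu3Sn•, which abstracts iodine from C12; the nucleophilic primary radical adds to C13, the β-carbon of the enoate, and the tertiary C16 radical expels PhSO2•, which regenerates Bu3Sn• from the ditin, so that the C12-C13 bond, the C13 stereocentre and the C16=C17 methylidene ester should all appear in one neutral chain step that contains no hydrogen donor. The closest known reaction type is radical allyl transfer (SH2′ addition-fragmentation) to 2-(sulfonylmethyl)acrylates, run here intramolecularly. Ring C closes in the 6-exo-trig mode through a chair in which C9-C10, C8-C6 and the C11 silyloxy group are equatorial. C13 is controlled by the quaternary C8, whose axial lactone carbonyl C7 would be syn-diaxial to an axial enoate, so the acceptor lies equatorial and H13 ends axial as in 25, and both olefin isomers of 23 converge on the same C16 radical. The step needs iodine abstraction to outrun stannyl attack on the enoate, and 6-exo closure to outrun 1,5-hydrogen transfer from C14 and 7-endo attack; the weak C-I bond, the polarity match, the gauche placement of the two arms on the rigid 3-oxabicyclo[3.2.1]octanone and high dilution should secure this.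

**Step 17**
Reactants: 24 silyl ether
Product: 25 target CNP0421185.1
Conditions: HF·pyridine, pyridine, THF, 0 °C to rt
Reagents that add atoms: none
Why: Fluoride desilylation in a buffered acidic medium frees O11 without O1-to-O11 acetyl migration, lactone opening or conjugate addition to the acrylate.

**Compound list**

1 | 4,4-dimethylcyclohex-2-en-1-one | CC1(C)CCC(=O)C=C1 | starting material
2 | hex-1-yne | CCCCC#C | starting material
3 | (E)-hex-1-enylzirconocene chloride | CCCC/C=C/[Zr](Cl)(C1C=CC=C1)C1C=CC=C1 | intermediate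
4 | (2R,3S)-3-[(E)-hex-1-enyl]-2-(hydroxymethyl)-4,4-dimethylcyclohexan-1-one | O=C1CCC(C)(C)[C@@H](/C=C/CCCC)[C@@H]1CO | intermediate
5 | primary mesylate of 4 | O=C1CCC(C)(C)[C@@H](/C=C/CCCC)[C@@H]1COS(C)(=O)=O | intermediate
6 | (3R)-3-[(E)-hex-1-enyl]-4,4-dimethyl-2-methylidenecyclohexan-1-one | O=C1CCC(C)(C)[C@@H](/C=C/CCCC)C1=C | intermediate
7 | (1S,3R)-3-[(E)-hex-1-enyl]-4,4-dimethyl-2-methylidenecyclohexan-1-ol | O[C@H]1CCC(C)(C)[C@@H](/C=C/CCCC)C1=C | intermediate
8 | (3S,4S,8R)-8-[(E)-hex-1-enyl]-7,7-dimethyl-1-oxaspiro[2.5]octan-4-ol | O[C@H]1CCC(C)(C)[C@@H](/C=C/CCCC)[C@]12CO2 | intermediate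
9 | (3S,4S,8R)-8-[(E)-hex-1-enyl]-7,7-dimethyl-1-oxaspiro[2.5]octan-4-yl acetate | CC(=O)O[C@H]1CCC(C)(C)[C@@H](/C=C/CCCC)[C@]12CO2 | intermediate
10 | (3S,4S,8R)-8-formyl-7,7-dimethyl-1-oxaspiro[2.5]octan-4-yl acetate | CC(=O)O[C@H]1CCC(C)(C)[C@@H](C=O)[C@]12CO2 | intermediate
11 | (2R)-but-3-ene-1,2-diol | OC[C@H](O)C=C | starting material
12 | (2R)-2-hydroxybut-3-en-1-yl prop-2-enoate | C=CC(=O)OC[C@H](O)C=C | intermediate
13 | (2R)-2-(tert-butyldimethylsilyloxy)but-3-en-1-yl prop-2-enoate | C=CC(=O)OC[C@H](O[Si](C)(C)C(C)(C)C)C=C | intermediate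
14 | (5R)-5-(tert-butyldimethylsilyloxy)-5,6-dihydro-2H-pyran-2-one | O=C1OC[C@H](O[Si](C)(C)C(C)(C)C)C=C1 | intermediate
15 | trans-3,4-dibromide of 14 (anti adduct, C4-Br trans to OTBS drawn) | O=C1OC[C@H](O[Si](C)(C)C(C)(C)C)[C@@H](Br)[C@@H]1Br | intermediate
16 | (5R)-3-bromo-5-(tert-butyldimethylsilyloxy)-5,6-dihydro-2H-pyran-2-one | O=C1OC[C@H](O[Si](C)(C)C(C)(C)C)C=C1Br | intermediate
17 | (5R)-3-allyl-5-(tert-butyldimethylsilyloxy)-5,6-dihydro-2H-pyran-2-one | O=C1OC[C@H](O[Si](C)(C)C(C)(C)C)C=C1CC=C | intermediate
18 | methyl 2-(bromomethyl)prop-2-enoate | C=C(CBr)C(=O)OC | starting material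
19 | methyl 2-[(phenylsulfonyl)methyl]prop-2-enoate | C=C(CS(=O)(=O)c1ccccc1)C(=O)OC | intermediate
20 | Giese/aldol adduct with the C7-O12 lactone intact and free C20-OH and C6-OH | O1C[C@H](O[Si](C)(C)C(C)(C)C)[C@H]([C@]2(CC=C)C1=O)[C@]3(CO)[C@@H](OC(C)=O)CCC(C)(C)[C@H]3[C@@H]2O | intermediate
21 | bridged 7,20-lactone, 1-OAc, 6-OH, C8 allyl, 11-OTBS, C12-OH | OC[C@H](O[Si](C)(C)C(C)(C)C)[C@@H]2[C@]3(CC=C)C(=O)OC[C@]21[C@@H](OC(C)=O)CCC(C)(C)[C@H]1[C@@H]3O | intermediate
22 | (Z)-allyl sulfone enoate alcohol | OC[C@H](O[Si](C)(C)C(C)(C)C)[C@@H]2[C@]3(C/C=C(\CS(=O)(=O)c4ccccc4)C(=O)OC)C(=O)OC[C@]21[C@@H](OC(C)=O)CCC(C)(C)[C@H]1[C@@H]3O | intermediate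
23 | C12 iodide of 22 | IC[C@H](O[Si](C)(C)C(C)(C)C)[C@@H]2[C@]3(C/C=C(\CS(=O)(=O)c4ccccc4)C(=O)OC)C(=O)OC[C@]21[C@@H](OC(C)=O)CCC(C)(C)[C@H]1[C@@H]3O | intermediate
24 | 11-O-TBS ether of the target | C=C(C(=O)OC)[C@@H]1C[C@H](O[Si](C)(C)C(C)(C)C)[C@@H]2[C@]3(C1)C(=O)OC[C@]21[C@@H](OC(C)=O)CCC(C)(C)[C@H]1[C@@H]3O | intermediate
25 | CNP0421185.1 | C=C(C(=O)OC)[C@@H]1C[C@H](O)[C@@H]2[C@]3(C1)C(=O)OC[C@]21[C@@H](OC(C)=O)CCC(C)(C)[C@H]1[C@@H]3O | target

**Step count and risks**

Total steps: 17. Longest linear sequence: 11 (steps 1-6 and 13-17).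

**Step 13.** The titanium enolate may be protonated, or the aldehyde may be masked as its C20-O hemiacetal, before the aldol closure can follow the hindered radical addition.
- The fallback sets out from 10 and 17 and splits the event into known operations.
- The titanocene(III) epoxide/acceptor coupling is run as above, but the enolate is quenched with N-bromosuccinimide to give the α-bromo lactone F1.
- F1 is treated with SmI2 in THF at -78 °C. This intramolecular Reformatsky aldol passes through a more reactive samarium(III) enolate.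
- Warming completes the acyl shift, and the route is rejoined at 21.

**Step 14.** Metathesis between the allyl group on the quaternary C8 and the hindered 1,1-disubstituted partner may be too slow, so that olefin isomerisation and catalyst decay take over.
- The fallback sets out from 21.
- Lemieux-Johnson cleavage (OsO4 cat., NaIO4) gives the C13 aldehyde F2.
- The known conjugate addition/Horner-Wadsworth-Emmons cascade (PhSNa, trimethyl 2-phosphonoacrylate, THF) turns F2 into the allyl sulfide F3.
- Oxidation of the sulfur with mCPBA rejoins the route at 22.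

**Step 16.** The rotamer about C9-C11 that points C12 at C13 also pushes the silyl ether against the C1 acetate. Closure may then become slower than 1,5-hydrogen transfer from C14 or stannyl attack on the enoate.
- The fallback sets out from 23 and reverses the order of the last two operations.
- HF·pyridine first gives the iodohydrin F4. Its small 11-OH can hydrogen-bond to the C1 acetate and so hold the reactive rotamer.
- The same ditin-mediated allyl transfer on F4 then comes back to the route directly at 25.

**Further compounds**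

F1 | step 13 | α-bromo lactone, C7-O12 ring intact, open hydroxy aldehyde form (either C8 epimer serves) | O1C[C@H](O[Si](C)(C)C(C)(C)C)[C@H]([C@@](Br)(CC=C)C1=O)[C@]2(CO)[C@@H](OC(C)=O)CCC(C)(C)[C@H]2C=O
F2 | step 14 | C13 aldehyde from 21 | OC[C@H](O[Si](C)(C)C(C)(C)C)[C@@H]2[C@]3(CC=O)C(=O)OC[C@]21[C@@H](OC(C)=O)CCC(C)(C)[C@H]1[C@@H]3O
F3 | step 14 | (Z)-allyl phenyl sulfide enoate alcohol | OC[C@H](O[Si](C)(C)C(C)(C)C)[C@@H]2[C@]3(C/C=C(\CSc4ccccc4)C(=O)OC)C(=O)OC[C@]21[C@@H](OC(C)=O)CCC(C)(C)[C@H]1[C@@H]3O
F4 | step 16 | 11-hydroxy C12 iodide (iodohydrin) | IC[C@H](O)[C@@H]2[C@]3(C/C=C(\CS(=O)(=O)c4ccccc4)C(=O)OC)C(=O)OC[C@]21[C@@H](OC(C)=O)CCC(C)(C)[C@H]1[C@@H]3O
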